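The lactone carbons are numbered from the carbonyl (C1) round to the oxygen-bound CH2 (C34). The 35-membered ring is cut at C17–C18, directly across the ring from the ester O–C1 linkage. Each fragment then holds seventeen carbons, and the two are the acid and the alcohol form of the same ω-alkynyl chain. One copper-mediated oxidative alkyne–alkyne coupling makes C17–C18 and closes the only ring as a C16–C19 conjugated diyne, which hydrogenation then saturates. The cyclisation substrate is the unprotected open-chain ester of heptadec-16-ynoic acid with heptadec-16-yn-1-ol, with a terminal alkyne at each end. Both halves come from one ω-bromo acid.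

Key step: step 4

Remark on the chemistry: the target has no stereocentre and no stereogenic double bond, so no stereocontrol is needed. 15-Bromopentadecanoic acid and the lithium acetylide–ethylenediamine complex (LiC≡CH·H2NCH2CH2NH2) are taken as catalogue chemicals.

Step 1
Reactants: 1 15-bromopentadecanoic acid; 2 lithium acetylide–ethylenediamine complex
Product: 5 heptadec-16-ynoic acid, via lithium 15-bromopentadecanoate 3 (not isolated), via lithium heptadec-16-ynoate 4 (not isolated)
Conditions: 2 (3.5 equiv), DMSO, 15 °C to rt; then aq HCl
Reagents that add atoms: none
Why: Acetylide SN2 alkylation, in which the first equivalent of LiC≡CH converts the acid into its unreactive lithium carboxylate and further acetylide displaces the unhindered primary bromide in dipolar aprotic DMSO, the standard preparation of ω-alkynoic acids from ω-bromo acids.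

Step 2
Reactants: 5 heptadec-16-ynoic acid (about half of the batch)
Product: 6 heptadec-16-yn-1-ol
Conditions: LiAlH4 (2 equiv), THF, 0 °C to 40 °C; then H2O, aq NaOH (Fieser work-up)
Reagents that add atoms: none
Why: LiAlH4 reduction of a carboxylic acid to the primary alcohol, which leaves an isolated, unactivated alkyne untouched in THF at this temperature, any metalated terminal C–H being restored on aqueous work-up.

Step 3
Reactants: 5 heptadec-16-ynoic acid; 6 heptadec-16-yn-1-ol
Product: 7 heptadec-16-yn-1-yl heptadec-16-ynoate
Conditions: DCC (1.1 equiv), DMAP (0.1 equiv), CH2Cl2, 0 °C to rt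
Reagents that add atoms: none
Why: Steglich esterification, in which the carbodiimide activates the acid and DMAP relays the acyl group to the unhindered primary alcohol under neutral conditions that do not affect either terminal alkyne.

Step 4
Reactants: 7 heptadec-16-yn-1-yl heptadec-16-ynoate
Product: 8 oxacyclopentatriaconta-17,19-diyn-2-one
Conditions: Cu(OAc)2 (10 equiv), pyridine/Et2O (5:1), 45 °C, N2; 7 added by syringe pump over 24 h to a final concentration of about 1 mM
Reagents that add atoms: none
Why: This is the Eglinton variant of the Glaser oxidative alkyne coupling: pyridine/acetate removes the terminal proton of each copper-coordinated alkyne, the two copper acetylide ends of one molecule meet in a dinuclear divalent-copper assembly, and reductive elimination forms the C17–C18 sp–sp bond while two monovalent copper centres leave, excess Cu(OAc)2 being the stoichiometric oxidant. The closest known reaction class is the copper-mediated cyclisation of α,ω-diynes and diyne esters to macrocyclic 1,3-diynes by slow addition. Ring closure is a head-to-tail macrocyclisation giving the single 35-membered ring with all four sp carbons endocyclic, and tethers of fourteen and fifteen methylenes span the linear C15–C20 segment without strain. No stereocentre is created. The selectivity required is ring closure over chain growth, enforced by syringe-pump addition of 7 into a large excess of warm oxidant so that uncoupled terminal alkyne never accumulates. Both ends are the same functional group, so no hetero-selectivity or regiochemical issue arises, and the ester does not react with Cu(OAc)2 in pyridine.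

Step 5
Reactants: 8 oxacyclopentatriaconta-17,19-diyn-2-one
Product: 9 oxacyclopentatriacontan-2-one
Conditions: H2 (1–3 atm), 10% Pd/C, EtOAc/THF, rt
Reagents that add atoms: none
Why: Heterogeneous catalytic hydrogenation over Pd/C should saturate both triple bonds of the conjugated diyne completely (four equivalents of H2), while the lactone is inert and no stereocentre arises.

Compound list
1 | 15-bromopentadecanoic acid | OC(=O)CCCCCCCCCCCCCCBr | starting material
2 | lithium acetylide–ethylenediamine complex (LiC≡CH·H2NCH2CH2NH2) | [Li]C#C.NCCN | starting material
3 | lithium 15-bromopentadecanoate | [Li+].[O-]C(=O)CCCCCCCCCCCCCCBr | intermediate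
4 | lithium heptadec-16-ynoate | [Li+].[O-]C(=O)CCCCCCCCCCCCCCC#C | intermediate
5 | heptadec-16-ynoic acid | OC(=O)CCCCCCCCCCCCCCC#C | intermediate
6 | heptadec-16-yn-1-ol | OCCCCCCCCCCCCCCCC#C | intermediate
7 | heptadec-16-yn-1-yl heptadec-16-ynoate | C#CCCCCCCCCCCCCCCC(=O)OCCCCCCCCCCCCCCCC#C | intermediate
8 | oxacyclopentatriaconta-17,19-diyn-2-one | O=C1CCCCCCCCCCCCCCC#CC#CCCCCCCCCCCCCCCCO1 | intermediate
9 | oxacyclopentatriacontan-2-one (achiral) | O=C1CCCCCCCCCCCCCCCCCCCCCCCCCCCCCCCCCO1 | target

Total step count: 5. Longest linear sequence: 5 steps (1 → 5 → 6 → 7 → 8 → 9).

Steps most likely to fail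

Step 4: intermolecular coupling may outrun ring closure, giving linear oligomers and cyclic dimers. The fallback makes the C17–C18 bond intermolecularly and closes the ring at the ester instead. It sets out from alkynol 6 (with acid 5) and comes back at 8. Alkynol 6 would be brominated at the alkyne terminus (NBS, cat. AgNO3, acetone, rt) to 17-bromoheptadec-16-yn-1-ol F1. Cadiot–Chodkiewicz heterocoupling of F1 with acid 5 (cat. CuCl, NH2OH·HCl, aqueous EtNH2, MeOH/THF, 0 °C to rt) would give 34-hydroxytetratriaconta-16,18-diynoic acid F2. Yamaguchi macrolactonisation of F2 (2,4,6-trichlorobenzoyl chloride, Et3N, THF, then slow addition to DMAP in refluxing toluene) would deliver diyne lactone 8, after which step 5 follows unchanged.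

Step 1: the aggregated, poorly soluble bromo carboxylate may react sluggishly, so that dehydrobromination and incomplete substitution compete. The fallback carries out the acetylide alkylation at the alcohol oxidation level on a neutral substrate and inverts the redox relation of the two halves. It sets out from 1 and comes back at 6. Bromo acid 1 would be reduced chemoselectively with BH3·THF (0 °C to rt) to 15-bromopentadecan-1-ol F3. F3 would be protected with 3,4-dihydro-2H-pyran and PPTS in CH2Cl2 as 2-[(15-bromopentadecyl)oxy]oxane F4. Alkylation of F4 with 2 in DMSO would give 2-(heptadec-16-yn-1-yloxy)oxane F5. Deprotection (PPTS, MeOH, 50 °C) would give alkynol 6. Acid 5 would then be obtained from part of 6 by Jones oxidation (CrO3, H2SO4, acetone, 0 °C), so step 2 is not needed and the route resumes at step 3.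

Step 3: the activated acid may rearrange to the unreactive N-acylurea before the waxy alcohol captures it, and the urea by-product may be hard to remove. The fallback forms the ester by O-alkylation of the carboxylate instead of acylation of the alcohol. It sets out from 6 and comes back at 7. Alcohol 6 would be converted (MsCl, Et3N, CH2Cl2, 0 °C) into heptadec-16-yn-1-yl methanesulfonate F6. The cesium salt of acid 5 (Cs2CO3, DMF, 50 °C) would then displace the mesylate to give ester 7.

Further compounds
F1 | step 4 | 17-bromoheptadec-16-yn-1-ol | OCCCCCCCCCCCCCCCC#CBr
F2 | step 4 | 34-hydroxytetratriaconta-16,18-diynoic acid | OC(=O)CCCCCCCCCCCCCCC#CC#CCCCCCCCCCCCCCCCO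
F3 | step 1 | 15-bromopentadecan-1-ol | OCCCCCCCCCCCCCCCBr
F4 | step 1 | 2-[(15-bromopentadecyl)oxy]oxane (racemic) | BrCCCCCCCCCCCCCCCOC1CCCCO1
F5 | step 1 | 2-(heptadec-16-yn-1-yloxy)oxane (racemic) | C#CCCCCCCCCCCCCCCCOC1CCCCO1
F6 | step 3 | heptadec-16-yn-1-yl methanesulfonate | C#CCCCCCCCCCCCCCCCOS(C)(=O)=O
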